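At early times substrate and reagent fill the open intermediate while little of it has yet left for product, so I want to know how far that exit runs in each flask.

| setting | gamma | eta | zeta | delta |
|---|---|---|---|---|
| substrate | 10 mM | 10 mM | 10 mM | 10 mM |
| reagent | 1.50 equiv | 1.50 equiv | 1.50 equiv | 1.50 equiv |
| capture agent | 1.00 mM | 1.00 mM | 1.00 mM | 1.00 mM |
| temperature | 110 °C | 125 °C | 140 °C | 95 °C |
| time | 8.0 min | 8.0 min | 8.0 min | 8.0 min |

    substrate + reagent ⇌ open intermediate (K1 = 96 M⁻¹, k1 = 0.342 M⁻¹ s⁻¹, Ea1 = 55.0 kJ mol⁻¹, ΔH1 = −40.0 kJ mol⁻¹)
    open intermediate + capture agent → trapped intermediate (k2 = 0.282 M⁻¹ s⁻¹, Ea2 = 58.0 kJ mol⁻¹)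
    open intermediate ⇌ product + released group (K3 = 0.0203 M, k3 = 0.00191 s⁻¹, Ea3 = 121 kJ mol⁻¹, ΔH3 = −66.0 kJ mol⁻¹)
    (constants at 110 °C)

- constants are those at 110 °C; use the activation energies and enthalpies for any other temperature

- the flask with the highest amount of open intermediate, in percent of the substrate charged ("all alike" if they lie within 1.5 percentage points) (gamma / eta / zeta / delta / all alike)
- final open intermediate, as a percentage of the substrate charged, in gamma
- final open intermediate, as a percentage of the substrate charged, in eta
- final open intermediate, as a percentage of the substrate charged, in zeta
- final open intermediate, as a percentage of the substrate charged, in delta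

I count turnovers. Corrected by its activation energy, the forward exit constant in delta is 4.06 × 10⁻⁴ s⁻¹, which over 8.0 min gives 0.195. I call this N, the number of turnovers of the open intermediate through the forward exit step during the run, the rate constant at the flask's temperature times the time. N is 0.917 in gamma, 3.83 in eta and 14.5 in zeta. So delta has the lowest count, and I expect it to hold the most open intermediate.

But the cold also slows the entry, so delta may not have filled. The entry equilibrium constant in delta is 160 M⁻¹, which allows 59.2% of the substrate charged. With an entry constant of 0.169 M⁻¹ s⁻¹, the exact integral of this second-order reversible step has the exponent 1.58 at the end of the run, so delta fills to 49.4% if nothing leaves.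

Something does leave, however. The same integral gives the filling curve a time-mean level of 32.5%, and the capture agent adds a smaller count, 0.0645, than the exit. Taking both counts on that mean level, I commit to 40.9% in delta. A further objection stands against the hot flasks: N counts the forward step, and the exit is reversible, so a count above one in eta and zeta points to a level held by equilibrium, not to an empty flask. That is thermodynamic control there against kinetic control in delta, and I leave those levels uncomputed.

The forecast names delta, with 30% (26% to 34%) in gamma, 19% (16.5% to 22%) in eta, 18% (15.5% to 20.5%) in zeta and 44% (39% to 48%) in delta, since “the strongly activated step to product drains it”.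

The simulation gives 29.0% in gamma, 18.4% in eta, 17.9% in zeta and 42.8% in delta, the highest and 1.9 percentage points above my reckoning. At the end of delta the forward exit runs 3.7 times as fast as capture. Dividing the 5.82% of product in delta by N gives a mean level of about 29.8% over the run, lower than the open intermediate standing at the end.

Delta read at 30 min has N = 0.731, and holding the open intermediate at its level of 42.8% gives about 31.3% product. The computed flask holds 27.3% product, with 35.1% open intermediate.

The numbers of this flask come from no measurement; no experiment stands behind them.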